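## Structural features

The target is a single carbocycle, a cyclohexene numbered here C1 (CHOAc), C2 (CH2), C3 (CHBr), C4 (CMe2), C5 (=CH) and C6 (=C), with a two-carbon chain on C6 made of C7 (CHBr) and C8 (CH2Cl). The ring stereocentres C1 (R) and C3 (S) are 1,3-related across the C2 methylene, with oxygen and bromine cis. The third stereocentre, C7 (R), lies outside the ring, one sp2 carbon away from C1. Three functions are fragile: the allylic acetate at C1, the secondary allylic bromide at C7 (ionisation, allylic transposition, bromide exchange) and the vicinal C7-bromide/C8-chloride pair, which eliminates with base. The real difficulty is the C3–Br bond: C3 is flanked by the quaternary C4, so bromide cannot be brought in by displacement and must arrive by capture of a cationic carbon, in the correct relation to C1. The key step exploits the segment C1(O)–C2H2–C3(Br)–C4 (no hydrogen): this cis-1,3 oxygen/bromine pair beside a hydrogen-free carbon is what an aldehyde at C1 and a terminal vinyl group C2=C3 give in a bromide-terminated Prins closure, which forms C1–C2 and C3–Br and closes the six-membered ring. The acyl group on C6 activates and chelates the aldehyde, makes the alkene geometry irrelevant, and later becomes the C7 stereocentre.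

## Logic of the disconnections

14 ⇒ 13. The C7–Br bond is cut first, because the allylic secondary bromide is the most labile function and is best made last. A halide is traded for a carbinol whose configuration can be set by reduction. The forward step must be a clean SN2 displacement with inversion: no ionisation, no help from the C1 ester, no allylic transposition.

13 ⇒ 12. The C7–H bond is cut, turning the carbinol into a ketone. One stereocentre disappears and the conjugating acyl group needed for ring formation is revealed. The reduction must obey the reagent and not the C1 centre, go 1,2, and leave the ester and both carbon–halogen bonds alone.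

12 ⇒ 11. The O–acyl bond at C1 is cut, and the acylation is given the task of selecting the enantiomer. This lets the ring be formed on racemic material with an achiral Lewis acid, at the price of forgoing half of 11. The forward step needs an acyl-transfer catalyst that tells the enantiomers of 11 apart and acylates the (R)-carbinol.

11 ⇒ 10. C1–C2 and C3–Br are cut together. This is the only cut that makes the hindered C3–Br bond without a displacement, and it removes the ring and both ring stereocentres at once, leaving 10, which is acyclic and achiral. Forward, bromide must capture C3 faster than the cation rearranges, and capture must be tied to the geometry of C–C bond formation so that O and Br end up cis.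

10 ⇒ 8 (through 9). The C8–Cl bond is cut and the C7 ketone is masked as an enol ether. A chloromethyl ketone would not survive organometallic steps, so it is unveiled immediately before the cyclisation. The chlorination must select the enol ether over the vinyl group and the enal, and 9 must relax to 10. A direct Knoevenagel assembly of 10 was set aside, because the formyl ketone donor it needs self-condenses more readily than it would attack a neopentyl aldehyde.

8 ⇒ 6 + 7. The C6–C7 bond is cut at an sp2 carbon. This separates the two-carbon side chain, supplied by 7, from the C1–C6 backbone. The forward coupling must tolerate a free aldehyde and a terminal alkene and proceed with retention at the double bond.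

6 ⇒ 2 + 3 (through 4 and 5). The C4–C5 bond is cut. The quaternary carbon and its vinyl group come from 3 in one operation, and the carbonyl group is transposed afterwards. The forward step needs attack through the tertiary (γ) carbon of 4 at the single free formyl group of 2.

2 ⇒ 1. The enol C–O bond is cut. This leads to symmetrical, commercial 1. The forward step only has to convert one of the two formyl groups into a vinylogous ester so that the other alone is attacked.

## Other disconnections considered

Alternative 1: The cut is at C1–O and at the ring itself. The six-membered ring is traced back to the bicyclic tribromide A1, (1S,3S,5S)-3,6,6-tribromo-2,2-dimethylbicyclo[3.1.0]hexane, which already holds the C3 bromide. Forward, AgOAc in AcOH would remove the endo bromide of the CBr2 bridge. Disrotatory opening of the three-membered ring would give a cyclic allyl cation that takes up acetate at C1 and leaves a vinyl bromide at C6, i.e. A2, (1R,5S)-2,5-dibromo-4,4-dimethylcyclohex-2-en-1-yl acetate.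
- In its favour: silver-assisted opening of fused gem-dibromocyclopropanes is a well-established reaction class. The acetate is installed directly, and capture at C1 rather than C5 is enforced by the quaternary C4. The vinyl bromide of A2 could be taken to 12 with the same coupling/chlorination pair as steps 3 and 4.
- Against it: the allyl cation is planar, so the face of acetate capture is decided only by the remote C3 bromine and the cis relation is not secured. The C3–Br centre would have to be made enantioenriched before the ring expansion, for which nothing better than a resolution is apparent. Silver ion may also attack the secondary C3 bromide.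
- Comparison: on structure, both plans deliver the brominated ring with the C1 oxygen, but only the chosen closure ties C1 to C3 in one transition state. On mechanism, Alternative 1 is the better of the two in precedent for the ring-forming event, and the chosen plan is the better in stereochemical coupling. On step economy the two are about equal.

Alternative 2: The cut is at C3–Br and C4–C5. It leads back to the acyclic vinylsilane A3, (2S,3E,4R)-2-[(tert-butyldimethylsilyl)oxy]-1-chloro-7-methyl-3-[(trimethylsilyl)methylidene]oct-6-en-4-yl acetate, in which C1 and C7 already carry their oxygen functions. Forward, Et2SBr·SbBrCl5 would deliver Br+ to the trisubstituted C3=C4 alkene and the silicon-bearing carbon C5 would attack C4 ipso. The ring would close with loss of the silyl group to give A4, (1R,5S)-5-bromo-2-[(1S)-1-[(tert-butyldimethylsilyl)oxy]-2-chloroethyl]-4,4-dimethylcyclohex-2-en-1-yl acetate.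
- In its favour: the cation is tertiary, and a bromonium-initiated cation–olefin closure is the established way to place a secondary bromide next to a gem-dimethyl carbon. A chair transition state with equatorial acetate and equatorial bromine would relay the preset C1 configuration to C3, so the absolute configuration of the ring would not rest on a resolution. On this point Alternative 2 is the better plan.
- Against it: A3 holds two stereocentres and a trisubstituted vinylsilane of defined geometry and needs a long linear build-up. The closure must form the quaternary carbon by attack of a hindered, silyl-substituted sp2 carbon. Br+ also has competing partners (direct bromodesilylation, capture of the cation by the acetate carbonyl).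
- Comparison: on structure, A4 is further advanced at C7 but still needs desilylation and bromination, meeting the chosen route at 13. On mechanism it is the equal of the chosen plan in diastereocontrol and better in absolute control, but less certain in its terminating event. On step economy the chosen plan is clearly shorter.

Alternative 3: The cut is at C1–C6. It leads back to the acyclic iodo aldehyde A5, (3S,5Z,7R)-3-bromo-7-[(tert-butyldimethylsilyl)oxy]-8-chloro-6-iodo-4,4-dimethyloct-5-enal, with the C3 bromide and the C7 silyl ether in place. Forward, CrCl2 regenerated at a cathode, with NiCl2 as co-catalyst, would turn the C6–I bond into a C–Cr bond that adds to the C1 aldehyde (Nozaki–Hiyama–Kishi closure). The product would be the allylic alcohol A6, (1R,5S)-5-bromo-2-[(1S)-1-[(tert-butyldimethylsilyl)oxy]-2-chloroethyl]-4,4-dimethylcyclohex-2-en-1-ol.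
- In its favour: no carbocation is involved. Alkenyl–Cr species add to aldehydes chemoselectively in the presence of ethers and alkyl chlorides, ring closures of this kind are reliable, and chromium is used catalytically. In the reliability of the C–C bond-forming event it is the equal of, or better than, the chosen step.
- Against it: the hardest bond, C3–Br next to the quaternary carbon, is pushed back into an acyclic chain where no good enantioselective method is apparent. A5 is a β-bromo aldehyde prone to loss of HBr, and low-valent chromium or the cathode may reduce its C–Br bond. The new C1 centre would depend on 1,3-induction without a clear bias. A6 is still three operations (acetylation, desilylation, bromination) from 14.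
- Comparison: on structure, the chosen plan solves C3–Br and the ring in one step, Alternative 3 only the ring. On mechanism, Alternative 3 is milder and at least equal in functional-group tolerance. On step economy it is longer both before and after the closure.

Key step: step 5

Remark: the halo-Prins closure is run with achiral TiBr4, so 11 is the cis racemate (named and drawn as the (4S,6R) enantiomer that is carried on); the absolute configuration is fixed in step 6.

Step 1
Reactants: 1 2-bromopropanedial (bromomalonaldehyde)
Product: 2 (2Z)-2-bromo-3-(propan-2-yloxy)prop-2-enal
Conditions: i-PrOH (3 equiv), TsOH·H2O (2 mol %), cyclohexane, reflux, Dean–Stark trap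
Reagents that add atoms: propan-2-ol, CC(C)O
Why: Acid-catalysed O-alkylation of the enol form of a 1,3-dialdehyde (vinylogous esterification) with azeotropic removal of water; one formyl group becomes a vinylogous ester, so only the other is attacked in step 2.

Step 2
Reactants: 3 1-chloro-3-methylbut-2-ene (prenyl chloride); 2 (2Z)-2-bromo-3-(propan-2-yloxy)prop-2-enal
Product: 6 (2Z)-2-bromo-4,4-dimethylhexa-2,5-dienal, via prenylmagnesium chloride 4 (not isolated), via the racemic 1,2-adduct dienol 5 (not isolated)
Conditions: Mg, THF, 0 °C (3 → 4); then 2, THF, −78 °C; then 1 M HCl, THF, 0 °C → rt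
Reagents that add atoms: water, O
Why: Allylic Grignard reagents add to aldehydes through a six-membered transition state at their γ-carbon, which creates the quaternary C4 with its vinyl group; aqueous acid then effects the Stork–Danheiser-type carbonyl transposition of the vinylogous ester (loss of propan-2-ol) to the α-bromo enal. Conjugate addition–elimination at the alkoxy-bearing carbon would lead to the same product.

Step 3
Reactants: 6 (2Z)-2-bromo-4,4-dimethylhexa-2,5-dienal; 7 tributyl(1-ethoxyethenyl)stannane
Product: 8 (2E)-2-(1-ethoxyethenyl)-4,4-dimethylhexa-2,5-dienal
Conditions: Pd(PPh3)4 (5 mol %), CuI (10 mol %), toluene, 80 °C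
Reagents that add atoms: none
Why: Stille coupling of an α-bromo enal with an α-alkoxyvinylstannane as a masked acyl group; oxidative addition of zerovalent palladium and reductive elimination proceed with retention at the double bond, and the free aldehyde and the terminal vinyl group are tolerated.

Step 4
Reactants: 8 (2E)-2-(1-ethoxyethenyl)-4,4-dimethylhexa-2,5-dienal
Product: 10 (2E)-2-(2-chloroacetyl)-4,4-dimethylhexa-2,5-dienal, via its (2Z)-isomer 9 (not isolated)
Conditions: NCS (1.05 equiv), THF/H2O 4:1, 0 °C; then I2 (5 mol %), CH2Cl2, visible light, rt
Reagents that add atoms: N-chlorosuccinimide, O=C1CCC(=O)N1Cl; water, O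
Why: Electrophilic chlorination of the enol ether at its terminal carbon and hydrolysis of the resulting oxocarbenium ion give the chloromethyl ketone (the chlorine counterpart of the usual NBS route to bromomethyl ketones); the isolated vinyl group is far less nucleophilic. Reversible iodine-atom addition then relaxes the kinetic Z isomer to the E isomer, in which the small formyl group and not the chloroacetyl group lies cis to the quaternary carbon.

Step 5
Reactants: 10 (2E)-2-(2-chloroacetyl)-4,4-dimethylhexa-2,5-dienal
Product: 11 rac-1-[(4S,6R)-4-bromo-6-hydroxy-3,3-dimethylcyclohex-1-en-1-yl]-2-chloroethan-1-one (cis racemate)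
Conditions: TiBr4 (1.5 equiv), CH2Cl2 (0.02 M), −78 → −40 °C; aq. NaHCO3
Reagents that add atoms: titanium tetrabromide, Br[Ti](Br)(Br)Br
Why: TiBr4 binds the formyl and ketone oxygens of 10 in a six-membered chelate, which makes C1 strongly electrophilic and leaves the acyl-substituted C5=C6 bond inert as a nucleophile; the terminal vinyl carbon C2 adds to C1 and bromide (from a TiBr5− counter-ion or a second TiBr4) is captured at C3, i.e. a halo-Prins carbocyclisation. The closest known reaction type is the Lewis-acid (TiCl4, TiBr4, Me2AlCl) cyclisation of hex-5-enals to cis-3-halocyclohexanols. The single ring is closed in a six-membered mode that is exo with respect to the C=O bond and endo with respect to the vinyl group. C1 and C3 are set relative to each other in a half-chair: the chelate holds the C1–O bond in the enone plane (pseudo-equatorial) and bromide adds to C3 anti-periplanar to the forming C1–C2 bond, which is the equatorial position, so O and Br come out cis; a chelated oxygen lies too far from C3 to hand over its own bromide, but the non-chelated array with axial O and syn delivery from the O–TiBr3 group leads to the same cis pair, which is also the more stable diequatorial isomer. The step needs cation capture to beat other outlets: C4 has no hydrogen, so the carbonyl-ene path is closed, and −78 °C in CH2Cl2 is chosen to suppress 1,2-methyl shift and chloride/bromide exchange at C8. It also needs the formyl group cis to C4: both acyl groups sit on C6, so 9 and 10 interconvert under the Lewis acid and only 10 can reach C2 (Curtin–Hammett), while the gem-dimethyl group and the cis alkene favour the folded conformer. No absolute control is attempted; 11 forms as the cis racemate and is resolved in step 6.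

Step 6
Reactants: 11 rac-1-[(4S,6R)-4-bromo-6-hydroxy-3,3-dimethylcyclohex-1-en-1-yl]-2-chloroethan-1-one (cis racemate)
Product: 12 (1R,5S)-5-bromo-2-(2-chloroacetyl)-4,4-dimethylcyclohex-2-en-1-yl acetate
Conditions: Burkholderia cepacia lipase (immobilised), vinyl acetate (3 equiv), MTBE, 30 °C, stopped near half conversion; chromatography
Reagents that add atoms: vinyl acetate, C=COC(C)=O
Why: Lipase-catalysed kinetic resolution by irreversible transesterification; by the empirical size rule for secondary carbinols (large group = the acyl-bearing sp2 carbon C6, medium group = the C2 methylene) the (R)-carbinol is the fast-reacting enantiomer, so the wanted acetate forms directly and the (4R,6S)-alcohol stays behind. No new stereocentre is made; the absolute configuration at C1 and C3 is selected here, and any leakage is removable as a diastereomer after step 7.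

Step 7
Reactants: 12 (1R,5S)-5-bromo-2-(2-chloroacetyl)-4,4-dimethylcyclohex-2-en-1-yl acetate
Product: 13 (1R,5S)-5-bromo-2-[(1S)-2-chloro-1-hydroxyethyl]-4,4-dimethylcyclohex-2-en-1-yl acetate
Conditions: (S)-2-methyl-CBS-oxazaborolidine (0.2 equiv), BH3·SMe2 (0.7 equiv), THF, −20 °C, slow addition of 12; MeOH quench
Reagents that add atoms: none
Why: Corey–Bakshi–Shibata reduction; the branched cyclohexenyl group acts as the large and the chloromethyl group as the small substituent, so the (S)-catalyst delivers hydride to the face that gives the (S)-chlorohydrin (the sense established for aryl chloromethyl ketones), under reagent control over the C1 centre. The ester, both alkyl halides and the hindered alkene are not touched at this temperature.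

Step 8
Reactants: 13 (1R,5S)-5-bromo-2-[(1S)-2-chloro-1-hydroxyethyl]-4,4-dimethylcyclohex-2-en-1-yl acetate
Product: 14 (1R,5S)-5-bromo-2-[(1R)-1-bromo-2-chloroethyl]-4,4-dimethylcyclohex-2-en-1-yl acetate
Conditions: PPh3 (1.3 equiv), CBr4 (1.3 equiv), CH2Cl2, −20 → 0 °C
Reagents that add atoms: tetrabromomethane, BrC(Br)(Br)Br
Why: Appel bromination; bromide displaces the alkoxyphosphonium group in an SN2 step with inversion, turning the (S)-carbinol into the (R)-bromide. Ionisation is disfavoured by the electron-withdrawing chloromethyl and acetoxy neighbours, and SN2′ attack at C5 is blocked by the adjacent quaternary carbon.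

## Compound list

1 | 2-bromopropanedial (bromomalonaldehyde) | O=CC(Br)C=O | starting material
2 | (2Z)-2-bromo-3-(propan-2-yloxy)prop-2-enal | CC(C)O/C=C(\Br)C=O | intermediate
3 | 1-chloro-3-methylbut-2-ene (prenyl chloride) | CC(C)=CCCl | starting material
4 | (3-methylbut-2-en-1-yl)magnesium chloride (prenylmagnesium chloride) | CC(C)=CC[Mg]Cl | intermediate (not isolated)
5 | (1Z)-2-bromo-4,4-dimethyl-1-(propan-2-yloxy)hexa-1,5-dien-3-ol (racemic carbinol) | CC(C)O/C=C(\Br)C(O)C(C)(C)C=C | intermediate (not isolated)
6 | (2Z)-2-bromo-4,4-dimethylhexa-2,5-dienal | O=C/C(Br)=C/C(C)(C)C=C | intermediate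
7 | tributyl(1-ethoxyethenyl)stannane | CCCC[Sn](CCCC)(CCCC)C(=C)OCC | starting material
8 | (2E)-2-(1-ethoxyethenyl)-4,4-dimethylhexa-2,5-dienal | O=C/C(C(=C)OCC)=C/C(C)(C)C=C | intermediate
9 | (2Z)-2-(2-chloroacetyl)-4,4-dimethylhexa-2,5-dienal | O=C/C(C(=O)CCl)=C/C(C)(C)C=C | intermediate (not isolated)
10 | (2E)-2-(2-chloroacetyl)-4,4-dimethylhexa-2,5-dienal | O=C/C(C(=O)CCl)=C\C(C)(C)C=C | intermediate
11 | rac-1-[(4S,6R)-4-bromo-6-hydroxy-3,3-dimethylcyclohex-1-en-1-yl]-2-chloroethan-1-one (cis racemate; the (4S,6R) enantiomer is drawn) | O[C@@H]1C[C@H](Br)C(C)(C)C=C1C(=O)CCl | intermediate
12 | (1R,5S)-5-bromo-2-(2-chloroacetyl)-4,4-dimethylcyclohex-2-en-1-yl acetate | CC(=O)O[C@@H]1C[C@H](Br)C(C)(C)C=C1C(=O)CCl | intermediate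
13 | (1R,5S)-5-bromo-2-[(1S)-2-chloro-1-hydroxyethyl]-4,4-dimethylcyclohex-2-en-1-yl acetate | CC(=O)O[C@@H]1C[C@H](Br)C(C)(C)C=C1[C@H](O)CCl | intermediate
14 | (1R,5S)-5-bromo-2-[(1R)-1-bromo-2-chloroethyl]-4,4-dimethylcyclohex-2-en-1-yl acetate | CC(=O)O[C@@H]1C[C@H](Br)C(C)(C)C=C1[C@@H](Br)CCl | target

## Step count and risk

Total step count: 8. Longest linear sequence: 8 steps (1 to 14); 3 and 7 enter as commercial building blocks in steps 2 and 3.

Least certain steps, in order of risk:

**Step 5 (key step).** Bromide capture at C3 may fail to keep pace with C–C bond formation. A free secondary cation would then relax before capture, which erodes the cis relationship and opens a 1,2-methyl shift from C4. Chloride/bromide exchange at C8 can set in on prolonged contact with the Lewis acid. The monosubstituted vinyl group is also a weak π-nucleophile, so intermolecular consumption of the activated dienal may compete.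
Fallback, aimed at the stereochemical failure: the closure is no longer relied on for the cis relation and C1 is corrected afterwards. The fallback sets out from 10, whose cyclisation product is in that event the C1 epimer rac-1-[(4S,6S)-4-bromo-6-hydroxy-3,3-dimethylcyclohex-1-en-1-yl]-2-chloroethan-1-one F1. Mitsunobu reaction (PPh3, DIAD, HCO2H, THF, 0 °C) should invert C1 to rac-(1R,5S)-5-bromo-2-(2-chloroacetyl)-4,4-dimethylcyclohex-2-en-1-yl formate F2; SN2′ attack is blocked at the neopentyl C5. Brief methanolysis (KHCO3 cat., MeOH, 0 °C) should then release the cis alcohol, and the route is rejoined at 11.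

**Step 8.** Configurational fidelity at C7 may be lost. The C1 acetoxy group can participate through a six-membered acyloxonium ion (net retention), the allylic phosphonium intermediate can ionise, and bromide ion can epimerise the allylic bromide once formed.
Fallback: activation and displacement are separated. Setting out from 13, sulfonylation (MsCl, Et3N, CH2Cl2, −30 °C) should give (1R,5S)-5-bromo-2-[(1S)-2-chloro-1-(methanesulfonyloxy)ethyl]-4,4-dimethylcyclohex-2-en-1-yl acetate F3. Displacement with LiBr (1.1 equiv, acetone, 0 °C) under controlled bromide concentration should then give the inverted bromide, rejoining the route at 14.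

**Step 6.** The enzyme may discriminate poorly or turn over slowly. The carbinol is flanked by a fully substituted sp2 carbon, and the chloromethyl ketone is an alkylating agent that could inactivate the catalytic histidine.
Fallback: the resolution is moved to the reduction. Setting out from 11, chemical acetylation (Ac2O, DMAP, pyridine, CH2Cl2, 0 °C) should give rac-(1R,5S)-5-bromo-2-(2-chloroacetyl)-4,4-dimethylcyclohex-2-en-1-yl acetate F4. (S)-CBS reduction as in step 7 then converts the two enantiomers into diastereomers: 13 and (1S,5R)-5-bromo-2-[(1S)-2-chloro-1-hydroxyethyl]-4,4-dimethylcyclohex-2-en-1-yl acetate F5. These are separated by chromatography and the route is rejoined at 13. The enantiomeric purity of 13 then rests on reagent control in both reductions.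

**Step 3.** The alkenyl–Pd intermediate may be diverted (Heck-type insertion into the terminal vinyl group, homocoupling), and the alkoxydiene–enal product may dimerise thermally by hetero-Diels–Alder reaction.
Fallback: organolithium acylation replaces the coupling/chlorination pair. Setting out from 6, acetalisation (HC(OMe)3, MeOH, PPTS, rt) should give (2Z)-2-bromo-1,1-dimethoxy-4,4-dimethylhexa-2,5-diene F6. Bromine–lithium exchange (t-BuLi, 2 equiv, Et2O, −78 °C) and acylation with 2-chloro-N-methoxy-N-methylacetamide should give (3Z)-1-chloro-3-(dimethoxymethyl)-5,5-dimethylhepta-3,6-dien-2-one F7. Mild hydrolysis (aq. HCO2H, THF, 0 °C) releases 9, which is equilibrated as in step 4, and the route is rejoined at 10.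

## Further compounds

F1 | step 5 | rac-1-[(4S,6S)-4-bromo-6-hydroxy-3,3-dimethylcyclohex-1-en-1-yl]-2-chloroethan-1-one (trans racemate; one enantiomer drawn) | O[C@H]1C[C@H](Br)C(C)(C)C=C1C(=O)CCl
F2 | step 5 | rac-(1R,5S)-5-bromo-2-(2-chloroacetyl)-4,4-dimethylcyclohex-2-en-1-yl formate (cis racemate; one enantiomer drawn) | O=CO[C@@H]1C[C@H](Br)C(C)(C)C=C1C(=O)CCl
F3 | step 8 | (1R,5S)-5-bromo-2-[(1S)-2-chloro-1-(methanesulfonyloxy)ethyl]-4,4-dimethylcyclohex-2-en-1-yl acetate | CC(=O)O[C@@H]1C[C@H](Br)C(C)(C)C=C1[C@H](OS(C)(=O)=O)CCl
F4 | step 6 | rac-(1R,5S)-5-bromo-2-(2-chloroacetyl)-4,4-dimethylcyclohex-2-en-1-yl acetate (racemate of 12; one enantiomer drawn) | CC(=O)O[C@@H]1C[C@H](Br)C(C)(C)C=C1C(=O)CCl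
F5 | step 6 | (1S,5R)-5-bromo-2-[(1S)-2-chloro-1-hydroxyethyl]-4,4-dimethylcyclohex-2-en-1-yl acetate | CC(=O)O[C@H]1C[C@@H](Br)C(C)(C)C=C1[C@H](O)CCl
F6 | step 3 | (2Z)-2-bromo-1,1-dimethoxy-4,4-dimethylhexa-2,5-diene | COC(OC)/C(Br)=C/C(C)(C)C=C
F7 | step 3 | (3Z)-1-chloro-3-(dimethoxymethyl)-5,5-dimethylhepta-3,6-dien-2-one | COC(OC)/C(C(=O)CCl)=C/C(C)(C)C=C
A1 | alternative 1 | (1S,3S,5S)-3,6,6-tribromo-2,2-dimethylbicyclo[3.1.0]hexane | BrC1(Br)[C@H]2C[C@H](Br)C(C)(C)[C@@H]12
A2 | alternative 1 | (1R,5S)-2,5-dibromo-4,4-dimethylcyclohex-2-en-1-yl acetate | CC(=O)O[C@@H]1C[C@H](Br)C(C)(C)C=C1Br
A3 | alternative 2 | (2S,3E,4R)-2-[(tert-butyldimethylsilyl)oxy]-1-chloro-7-methyl-3-[(trimethylsilyl)methylidene]oct-6-en-4-yl acetate | CC(=O)O[C@H](CC=C(C)C)/C(=C\[Si](C)(C)C)[C@H](O[Si](C)(C)C(C)(C)C)CCl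
A4 | alternative 2 | (1R,5S)-5-bromo-2-[(1S)-1-[(tert-butyldimethylsilyl)oxy]-2-chloroethyl]-4,4-dimethylcyclohex-2-en-1-yl acetate | CC(=O)O[C@@H]1C[C@H](Br)C(C)(C)C=C1[C@H](O[Si](C)(C)C(C)(C)C)CCl
A5 | alternative 3 | (3S,5Z,7R)-3-bromo-7-[(tert-butyldimethylsilyl)oxy]-8-chloro-6-iodo-4,4-dimethyloct-5-enal | O=CC[C@H](Br)C(C)(C)/C=C(\I)[C@H](O[Si](C)(C)C(C)(C)C)CCl
A6 | alternative 3 | (1R,5S)-5-bromo-2-[(1S)-1-[(tert-butyldimethylsilyl)oxy]-2-chloroethyl]-4,4-dimethylcyclohex-2-en-1-ol | O[C@@H]1C[C@H](Br)C(C)(C)C=C1[C@H](O[Si](C)(C)C(C)(C)C)CCl
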